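The data were generated by integration with constants of no real substance, noise included.

We read this flask at 8.0 d, and in the delta run, which is this very flask followed so far, X moves by 1.8 percentage points between its last two readings, against a scatter of 1 point.

| setting | delta | eta | flask |
|---|---|---|---|
| Z | 0.020 M | 0.020 M | 0.020 M |
| D | 1 equiv | 1 equiv | 1.00 equiv |
| temperature | 90 °C | 96 °C | 90 °C |
| remark | the very flask that is asked about, followed so far | run made earlier |  |
| time |  |  | 8.0 d |

- delta (time / d: X / %, Z / %): 0.500: 24.4, 68.6; 0.833: 33.7, 55.5; 1.25: 40.8, 51.4; 2.50: 47.8, 41.4; 4.00: 48.5, 39.2; 6.00: 50.3, 40.4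
- eta (time / d: X / %, Z / %): 0.500: 28.1, 62.5; 0.833: 39.6, 50.7; 1.25: 46.5, 42.2; 2.50: 52.0, 37.3; 4.00: 53.4, 36.8; 6.00: 53.4, 36.1

(scatter of a reading: 1 percentage point)

- ash: at 8.0 d raise the temperature by 15 K, then wait 8.0 d
- oak: at 8.0 d take out 90% of the G then present, then wait 8.0 d
- larch: at 8.0 d add D, 100% of the amount charged, then wait 8.0 d
- elm: change nothing and wait 8.0 d more

- X, in percent of the Z first charged, at 8.0 d
- what to do for the largest gain in X; "none" if nothing gains more than 2 percentage points (ash / oak / larch / elm / none)
- X present, in percent of the Z first charged, after ash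
- X present, in percent of the Z first charged, after elm

- additions leave the volume as it is
- at the start none of Z is in solution
- a reading or a percentage of X counts all its forms, free or not

1. What we freeze. At 6.00 d the delta run leaves 9.30% of the charge outside X and solid Z, and we take that as dissolved Z, held steady while solid Z stands (40.4% at that reading). With it frozen, and one G per X, we carry the plateau number P = x·g/d, in fractions of the charge. The mean of the last two delta readings, x = 49.4%, gives P = 0.482.

2. Elm. P is already met, so we expect X to stay at 49.4%, which is also our value for now.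

3. Ash. The eta plateau, 53.4%, gives P = 0.612. Carrying that rise on geometrically over 15 K gives P = 0.875, so x = 59.5%.

4. Oak. With 90% of G gone, P is restored at x = 67.6%.

5. Larch. With a second charge of D added, so that the D charged in all is twice the first charge, P is restored at x = 77.0%, which is more than oak or ash give by hand.

6. The forecast. It gives 50% now, 50% after elm, 58% after ash, and chooses larch: “I take it as equilibrium, but D being consumed by a side reaction cannot be excluded.” Our ash value stands above its figure.

7. The flask. It gives 49.8% now, 49.8% after elm and 57.0% after ash. The best option is larch, gaining 41 points, against 22 points for oak and 7.2 points for ash.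

    L ⇌ X, rate k1*(cs1 - [X]) while solid is left; crystals form when [X] > cs1 (solubility = 7.20 mM, k = 4.30 h⁻¹)
    Z ⇌ E, rate k2*(cs2 - [E]) while solid is left; crystals form when [E] > cs2 (solubility = 2.10 mM, k = 0.810 h⁻¹)
    E + D ⇌ X + G (K = 3.40, k = 17.0 L mol⁻¹ h⁻¹, Ea = 80.0 kJ mol⁻¹, ΔH = 22.0 kJ mol⁻¹)
    (constants at 90 °C)

In this flask E + D ⇌ X + G relaxes with a half-life of 0.0988 d, far shorter than the 8.0 d before we look, which is thermodynamic control; its X gives P = 0.494, with E at 10.5% and L, which is counted in X and which P does not tell apart from dissolved X, at 13.8%. For the neighbour flask with 2.50 equiv of D, P gives x = 88.3%, but that flask holds 93.7% of X, with Z at 0% and L at 57.7%.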